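**Retrosynthetic overview**
- The target (a filixic acid BBB-type trimer, achiral) is released by hydrogenolysis of its tri-O-benzyl ether.
- Both outer six-membered β-triketone rings are disconnected at once. Each is cut at the bond between the butyryl-bearing ring carbon and its neighbouring enol carbon, and at the bond between the CMe2 carbon and its neighbouring enol carbon. This gives a tetra-acid chloride (two malonyl units on the central arene) and two molecules of a 2-silyloxy-4-methoxy-1,3-diene (two-directional [3+3] double C-acylation).
- Enabling feature: each outer ring is a 1,3,5-trioxygenated carbocycle made of a malonyl unit C(OH)–C(CH2Ar)–C(OH) and a ketone-derived unit CMe2–C(=O)–C(COPr). The quaternary CMe2 carbon prevents aromatisation. The mirror plane through the central benzene ring (through the butyryl-bearing carbon and the para C–OH) makes the two outer rings equivalent.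
- The tetra-acid chloride comes from commercial butyrylphloroglucinol by double formylation, O-benzylation, reductive Knoevenagel alkylation of Meldrum's acid, hydrolysis and chlorination. The diene comes from isobutyryl chloride and pent-1-yne via the ynone, methanol addition and α'-silylation.
- Ring order: the central benzene ring is bought; the two outer rings are formed simultaneously in step 9.

Key step: step 9

Remark: the β-triketone rings are written throughout in the enol tautomer used for the target; the target has no stereocentre, so no step has to control configuration; compound 1 (the antioxidant THBP) is taken as commercial.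

**Route**

Step 1
Reactants: 1 1-(2,4,6-trihydroxyphenyl)butan-1-one
Product: 2 5-butanoyl-2,4,6-trihydroxybenzene-1,3-dicarbaldehyde
Conditions: Cl2CHOMe (5 equiv), TiCl4 (6 equiv), CH2Cl2, −10 °C → rt; then 1 M aq. HCl, 0 °C
Reagents that add atoms: dichloromethyl methyl ether COC(Cl)Cl; water O
Why: Rieche formylation: the TiCl4-bound phenoxide directs the electrophile to the two unsubstituted ring carbons, the only nucleophilic carbon sites of the acylphloroglucinol, and hydrolysis of the α-chloro ethers releases both aldehydes without any possibility of over-reaction.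

Step 2
Reactants: 2 5-butanoyl-2,4,6-trihydroxybenzene-1,3-dicarbaldehyde
Product: 3 2,4,6-tris(benzyloxy)-5-butanoylbenzene-1,3-dicarbaldehyde
Conditions: BnBr (4 equiv), K2CO3 (5 equiv), KI (cat.), DMF, 60 °C
Reagents that add atoms: benzyl bromide BrCc1ccccc1
Why: Williamson etherification: all six ring carbons are substituted, so the three acidic, carbonyl-chelated phenols should only be O-benzylated, which masks them against the acid chlorides of steps 5 and 9.

Step 3
Reactants: 3 2,4,6-tris(benzyloxy)-5-butanoylbenzene-1,3-dicarbaldehyde; 4 Meldrum's acid (2.2 equiv)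
Product: 5 5,5'-{[2,4,6-tris(benzyloxy)-5-butanoyl-1,3-phenylene]bis(methylene)}bis(2,2-dimethyl-1,3-dioxane-4,6-dione)
Conditions: Hantzsch ester (diethyl 2,6-dimethyl-1,4-dihydropyridine-3,5-dicarboxylate, 2.4 equiv), L-proline (20 mol %), EtOH, rt
Reagents that add atoms: none
Why: Organocatalytic reductive Knoevenagel alkylation: each aldehyde condenses with Meldrum's acid and the arylidene is reduced in situ by hydride transfer from the Hantzsch ester, which stops at monoalkylation, while the aryl ketone, shielded by two ortho benzyloxy groups, should not condense.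

Step 4
Reactants: 5 bis(Meldrum's acid) adduct
Product: 6 2,2'-{[2,4,6-tris(benzyloxy)-5-butanoyl-1,3-phenylene]bis(methylene)}dipropanedioic acid
Conditions: 2 M aq. HCl, THF, 45 °C; extraction and concentration below 30 °C
Reagents that add atoms: water O
Why: Acid-catalysed hydrolysis of the isopropylidene acylals liberates the two malonic acid units well below the temperature at which monosubstituted malonic acids decarboxylate, and benzyl aryl ethers are stable to dilute aqueous acid.

Step 5
Reactants: 6 bis(malonic acid)
Product: 7 2,2'-{[2,4,6-tris(benzyloxy)-5-butanoyl-1,3-phenylene]bis(methylene)}dipropanedioyl tetrachloride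
Conditions: (COCl)2 (6 equiv), DMF (cat.), CH2Cl2, 0 °C → rt; evaporation, used crude
Reagents that add atoms: oxalyl chloride O=C(Cl)C(Cl)=O
Why: DMF-catalysed chlorination with oxalyl chloride under cold, non-basic conditions is the standard access to monosubstituted malonyl dichlorides, and the ketone and benzyl ethers should be inert.

Step 6
Reactants: 8 2-methylpropanoyl chloride; 9 pent-1-yne
Product: 10 2-methyloct-4-yn-3-one
Conditions: PdCl2(PPh3)2 (2 mol %), CuI (4 mol %), Et3N (1.2 equiv), THF, rt
Reagents that add atoms: none
Why: Acyl Sonogashira coupling: oxidative addition of the acid chloride to zerovalent palladium and transmetalation of the copper acetylide should give the ynone directly.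

Step 7
Reactants: 10 2-methyloct-4-yn-3-one
Product: 11 (E)-5-methoxy-2-methyloct-4-en-3-one
Conditions: NaOMe (10 mol %), MeOH, 0 °C → rt
Reagents that add atoms: methanol CO
Why: Base-catalysed oxa-Michael addition of methanol to the ynone places the methoxy group only on the β-carbon and so fixes which carbonyl of the latent 1,3-diketone is masked; the alkene geometry (E expected) is without consequence.

Step 8
Reactants: 11 (E)-5-methoxy-2-methyloct-4-en-3-one
Product: 12 (E)-5-methoxy-2-methyl-3-(trimethylsilyloxy)octa-2,4-diene
Conditions: LiN(iPr)2 (1.1 equiv), Me3SiCl (1.2 equiv, internal quench), THF, −78 °C → rt; pentane, filtration, distillation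
Reagents that add atoms: chlorotrimethylsilane C[Si](C)(C)Cl
Why: Kinetic α'-deprotonation of a vinylogous ester (Stork–Danheiser regiochemistry) at the isopropyl methine, the only C–H next to the carbonyl, and O-silylation of the cross-conjugated enolate should give the 2-silyloxy-4-methoxy-1,3-diene; the new tetrasubstituted alkene carries two identical methyl groups, so no geometry issue arises.

Step 9
Reactants: 7 tetra-acid chloride; 12 (E)-5-methoxy-2-methyl-3-(trimethylsilyloxy)octa-2,4-diene (2.05 equiv)
Product: 15 tri-O-benzyl ether of the target, via open-chain bis(β-keto acid chloride) 13 (not isolated), via bis(methyl enol ether) 14 (not isolated)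
Conditions: 12 added over 2 h to 7 (0.01 M), CH2Cl2, −78 °C → rt, 12 h; then 1 M aq. HCl, THF, rt
Reagents that add atoms: water O
Why: Proposed new method: the silyl enol ether terminus of 12 (the Me2C= carbon, activated directly by OSiMe3 and vinylogously by OMe) is C-acylated by one COCl of each malonyl unit with loss of Me3SiCl to give 13, in which the quaternary CMe2 carbon is already in place, and the second COCl (as such or as the acylketene formed by loss of HCl) is then captured by the α-carbon of the pendant β-methoxy enone to give 14, whose push-pull enol ether is hydrolysed to the butyryl group on acidic work-up. The closest known reaction type is the Effenberger cyclisation, in which malonyl dichloride doubly C-acylates the α and α' carbons of a ketone silyl or methyl enol ether to a cyclohexane-1,3,5-trione, fully substituted α-carbons included; what goes beyond it is the vinylogous ester α-carbon as the second nucleophile and the two-directional use of a tetra-acid chloride. Each of the two new rings closes by a 6-(enolexo)-exo-trig C-acylation. No stereocentre is created, because the malonyl CH centres of 13 end as enol carbons and the target is achiral. The step needs C- over O-acylation in the ring closure and cyclisation over chain growth: the enol ether oxygen is blocked as OMe, O-acylation at the ketone oxygen is reversible under the chloride-rich conditions whereas C-acylation is sealed by proton loss, either order of the two bond formations converges on 14, and slow addition of two equivalents of 12 to dilute 7 keeps the intramolecular six-ring closure ahead of a second intermolecular acylation.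

Step 10
Reactants: 15 tri-O-benzyl ether of the target
Product: 16 4,4'-[(5-butanoyl-2,4,6-trihydroxy-1,3-phenylene)bis(methylene)]bis(2-butanoyl-3,5-dihydroxy-6,6-dimethylcyclohexa-2,4-dien-1-one)
Conditions: H2 (1 atm), Pd/C (10 wt %), EtOAc, rt
Reagents that add atoms: none
Why: Hydrogenolysis of the three benzyl aryl ethers over Pd/C under neutral conditions, which the enolised β-triketone rings, the aryl ketone and the diarylmethane-type bridges should tolerate.

**Compound list**
1 | 1-(2,4,6-trihydroxyphenyl)butan-1-one (butyrylphloroglucinol, THBP) | CCCC(=O)c1c(O)cc(O)cc1O | starting material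
2 | 5-butanoyl-2,4,6-trihydroxybenzene-1,3-dicarbaldehyde | CCCC(=O)c1c(O)c(C=O)c(O)c(C=O)c1O | intermediate
3 | 2,4,6-tris(benzyloxy)-5-butanoylbenzene-1,3-dicarbaldehyde | CCCC(=O)c1c(OCc2ccccc2)c(C=O)c(OCc2ccccc2)c(C=O)c1OCc1ccccc1 | intermediate
4 | Meldrum's acid (2,2-dimethyl-1,3-dioxane-4,6-dione) | CC1(C)OC(=O)CC(=O)O1 | starting material
5 | 5,5'-{[2,4,6-tris(benzyloxy)-5-butanoyl-1,3-phenylene]bis(methylene)}bis(2,2-dimethyl-1,3-dioxane-4,6-dione) | CCCC(=O)c1c(OCc2ccccc2)c(CC2C(=O)OC(C)(C)OC2=O)c(OCc2ccccc2)c(CC2C(=O)OC(C)(C)OC2=O)c1OCc1ccccc1 | intermediate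
6 | 2,2'-{[2,4,6-tris(benzyloxy)-5-butanoyl-1,3-phenylene]bis(methylene)}dipropanedioic acid | CCCC(=O)c1c(OCc2ccccc2)c(CC(C(=O)O)C(=O)O)c(OCc2ccccc2)c(CC(C(=O)O)C(=O)O)c1OCc1ccccc1 | intermediate
7 | 2,2'-{[2,4,6-tris(benzyloxy)-5-butanoyl-1,3-phenylene]bis(methylene)}dipropanedioyl tetrachloride | CCCC(=O)c1c(OCc2ccccc2)c(CC(C(Cl)=O)C(Cl)=O)c(OCc2ccccc2)c(CC(C(Cl)=O)C(Cl)=O)c1OCc1ccccc1 | intermediate
8 | 2-methylpropanoyl chloride (isobutyryl chloride) | CC(C)C(=O)Cl | starting material
9 | pent-1-yne | CCCC#C | starting material
10 | 2-methyloct-4-yn-3-one | CCCC#CC(=O)C(C)C | intermediate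
11 | (E)-5-methoxy-2-methyloct-4-en-3-one | CCC/C(OC)=C\C(=O)C(C)C | intermediate
12 | (E)-5-methoxy-2-methyl-3-(trimethylsilyloxy)octa-2,4-diene | CCC/C(OC)=C\C(O[Si](C)(C)C)=C(C)C | intermediate
13 | open-chain bis(β-keto acid chloride) after the first C-acylation on each arm (not isolated; the two CH(COCl) centres are labile and undefined) | CCCC(=O)c1c(OCc2ccccc2)c(CC(C(Cl)=O)C(=O)C(C)(C)C(=O)/C=C(/OC)CCC)c(OCc2ccccc2)c(CC(C(Cl)=O)C(=O)C(C)(C)C(=O)/C=C(/OC)CCC)c1OCc1ccccc1 | intermediate
14 | cyclised bis(methyl enol ether), each outer ring carrying a 1-methoxybutylidene group (not isolated; geometry of the push-pull exocyclic alkene undefined and lost on hydrolysis) | CCCC(=O)c1c(OCc2ccccc2)c(CC2=C(O)C(C)(C)C(=O)C(=C(OC)CCC)C2=O)c(OCc2ccccc2)c(CC2=C(O)C(C)(C)C(=O)C(=C(OC)CCC)C2=O)c1OCc1ccccc1 | intermediate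
15 | tri-O-benzyl ether of the target: 4,4'-{[2,4,6-tris(benzyloxy)-5-butanoyl-1,3-phenylene]bis(methylene)}bis(2-butanoyl-3,5-dihydroxy-6,6-dimethylcyclohexa-2,4-dien-1-one) | CCCC(=O)C1=C(O)C(Cc2c(OCc3ccccc3)c(CC3=C(O)C(C)(C)C(=O)C(C(=O)CCC)=C3O)c(OCc3ccccc3)c(C(=O)CCC)c2OCc2ccccc2)=C(O)C(C)(C)C1=O | intermediate
16 | 4,4'-[(5-butanoyl-2,4,6-trihydroxy-1,3-phenylene)bis(methylene)]bis(2-butanoyl-3,5-dihydroxy-6,6-dimethylcyclohexa-2,4-dien-1-one) (CNP0086314.0) | CCCC(=O)C1=C(O)C(Cc2c(O)c(CC3=C(O)C(C)(C)C(=O)C(C(=O)CCC)=C3O)c(O)c(C(=O)CCC)c2O)=C(O)C(C)(C)C1=O | target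

**Step count**
Total steps: 10. Longest linear sequence: 7 steps (steps 1–5, 9, 10).

**Steps most likely to fail**

Step 9. The ring closure may proceed through oxygen instead of carbon (enol lactone formation), and intermolecular chain growth across the four acid chloride groups may outrun cyclisation. The fallback uses known chemistry; it sets out from compound 1 and comes back at compound 16. Compound 1 is geminally C-methylated at one ring carbon (MeI, NaOMe, MeOH, 0 °C → rt) to 2-butanoyl-3,5-dihydroxy-6,6-dimethylcyclohexa-2,4-dien-1-one (butyrylfilicinic acid) F1. F1 (2 equiv), compound 1 (1 equiv) and aqueous formaldehyde (2 equiv) are then condensed in dilute aqueous KOH at 0 °C → rt, the classical methylene bridging of acylphloroglucinols by hydroxymethylation and quinone methide capture. This should give 16 directly after chromatographic separation from homo-coupled material.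

Step 8. Deprotonation may occur at the γ-methylene of the propyl chain instead of at the isopropyl methine, giving the regioisomeric silyloxydiene, and the silyl group may be lost hydrolytically on isolation. The fallback avoids enolate regiochemistry altogether; it sets out from compound 7 and comes back at compound 15. Commercial 3-methylbut-3-en-2-one is converted by 1,4-hydrosilylation (Et3SiH, RhCl(PPh3)3 cat., 50 °C) into the regiodefined silyl enol ether triethyl[(3-methylbut-2-en-2-yl)oxy]silane F2. F2 (2 equiv) and 7 undergo the Effenberger cyclisation (Et2O/CH2Cl2, −78 °C → rt; aqueous work-up) to the tri-O-benzyl bis(filicinic acid) F3. Double C-butyrylation of F3 at the one free ring CH of each outer ring (butyric acid, DCC, DMAP, CH2Cl2, rt; O-acylation followed by DMAP-mediated O→C acyl shift) should lead to 15.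

Step 3. The double condensation may stall after the first aldehyde because each aldehyde is flanked by two ortho benzyloxy groups, or hydride transfer to the hindered arylidene may lag behind. The fallback replaces condensation and reduction by SN2 alkylation; it sets out from compound 3 and comes back at compound 6. NaBH4 (MeOH/THF, 0 °C) should reduce the two aldehydes selectively, the di-ortho-substituted aryl ketone being shielded, to the bis(hydroxymethyl) compound F4. PBr3 (CH2Cl2, 0 °C) gives the bis(bromomethyl) compound F5. Alkylation of excess sodium diethyl malonate (NaH, THF, 0 °C → rt) gives the tetraethyl ester F6. Saponification (KOH, EtOH/H2O, rt; then cold dilute HCl) returns to 6.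

**Further compounds**
F1 | step 9 | 2-butanoyl-3,5-dihydroxy-6,6-dimethylcyclohexa-2,4-dien-1-one (butyrylfilicinic acid) | CCCC(=O)C1=C(O)C=C(O)C(C)(C)C1=O
F2 | step 8 | triethyl[(3-methylbut-2-en-2-yl)oxy]silane | CC(C)=C(C)O[Si](CC)(CC)CC
F3 | step 8 | 4,4'-{[2,4,6-tris(benzyloxy)-5-butanoyl-1,3-phenylene]bis(methylene)}bis(3,5-dihydroxy-6,6-dimethylcyclohexa-2,4-dien-1-one) | CCCC(=O)c1c(OCc2ccccc2)c(CC2=C(O)C=C(O)C(C)(C)C2=O)c(OCc2ccccc2)c(CC2=C(O)C=C(O)C(C)(C)C2=O)c1OCc1ccccc1
F4 | step 3 | 1-[2,4,6-tris(benzyloxy)-3,5-bis(hydroxymethyl)phenyl]butan-1-one | CCCC(=O)c1c(OCc2ccccc2)c(CO)c(OCc2ccccc2)c(CO)c1OCc1ccccc1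
F5 | step 3 | 1-[2,4,6-tris(benzyloxy)-3,5-bis(bromomethyl)phenyl]butan-1-one | CCCC(=O)c1c(OCc2ccccc2)c(CBr)c(OCc2ccccc2)c(CBr)c1OCc1ccccc1
F6 | step 3 | tetraethyl 2,2'-{[2,4,6-tris(benzyloxy)-5-butanoyl-1,3-phenylene]bis(methylene)}dipropanedioate | CCCC(=O)c1c(OCc2ccccc2)c(CC(C(=O)OCC)C(=O)OCC)c(OCc2ccccc2)c(CC(C(=O)OCC)C(=O)OCC)c1OCc1ccccc1
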